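Take the share of solid substrate not yet turned into product, and work in powers of ten.

common to all: solid substrate 0.50 mM

|  | reagent | remark | time |
|---|---|---|---|
| south-east | 0.58 mM | run made earlier |  |
| west | 1.8 mM | run made earlier |  |
| summer | 1.00 mM |  | 3.0 min |
| noon | 3.00 mM |  | 1.0 min |

- south-east (time / s: product / %): 12.0: 34.2; 30.0: 48.7; 60.0: 56.9; 90.0: 62.5; 120: 67.2
- west (time / s: product / %): 12.0: 84.9; 30.0: 90.3; 60.0: 93.6; 90.0: 96.2; 120: 97.2

(standard deviation of a reading: 1 percentage point)

- the flask that ends with the higher amount of product, in percent of the solid substrate charged, or "neither" when 2 percentage points or less lies between them (summer / noon / neither)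
- final product, as a percentage of the solid substrate charged, in summer
- final product, as a percentage of the solid substrate charged, in noon

- solid, in amounts per volume of the solution: solid substrate
- at the start none of the solid substrate is in solution
- what has only dissolved of solid substrate counts as not reacted

*Where do the flasks summer and noon stand against the two runs?* On a logarithmic reagent scale with the south-east run at zero and the west run at one, summer sits at 0.481 and noon at 1.45. So summer is an interpolation and noon an extrapolation.

*Noon, then?* Its 1.0 min is a reading time of both runs. The unreacted shares there are 43.1% and 6.40%, and carried along that scale they give 2.71% unreacted, so I say 97.3% product.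

*But summer's 3.0 min lies beyond every reading.* Yes, so I need the tail slope: the powers of ten of unreacted share lost per minute late in a run. Between 60.0 s and 120 s it reads 0.119 min⁻¹ in south-east and 0.359 min⁻¹ in west, which puts summer at 0.202 min⁻¹. Summer's unreacted share at 120 s comes to 10.0%, and the tail slope takes it to 6.31%, so 93.7% product.

*Your weak spot?* The last west reading leaves 2.80% unreacted against a scatter of 1 percentage point, so the slope is soft. Still, I reckon 6.31% unreacted in summer at its own time and 2.71% in noon at its own time, and the margin is 2 points, so I say noon.

The forecast says noon, with summer at 90% (85% to 94%) and noon at 97% (94% to 99.5%). Its ground: “the effective rate constant falls with time, regardless of reagent level”. My summer figure stands above its value, inside its range.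

The flasks give 92.8% in summer and 97.2% in noon, so noon ends higher. The difference in reagent is the largest single effect: with it taken away, noon reads 80.1% instead of 97.2%.

    starting material + reagent → product, rate k1*[starting material]*[reagent]^1.5 (k = 4900 L¹·⁵ mol⁻¹·⁵ s⁻¹)
    solid substrate ⇌ starting material, rate k2*(cs2 - [starting material]) while solid is left; crystals form when [starting material] > cs2 (solubility = 0.480 mM, k = 0.550 s⁻¹)
    starting material ⇌ dormant form (K = 3.00, k = 0.0470 s⁻¹)

In summer, the tail slope carries 84.7% product at 1.50 min to 92.4% at the asked time. Carried from the neighbouring reading of the same recipe, 83.3% at 80 s, it gives 92.3%. Summer's tail comes in part from the dormant form, the resting state of what is unreacted there: at 3.00 min it holds 6.19% against 0.970% of starting material. With the step to the dormant form taken away, both ways, summer reads >99.9% instead of 92.8%.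

The data come from a simulation from invented constants; noise was put on by code.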